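## Analysis of the target

The target (23) is a resveratrol trimer in which a 2,3,4,5-tetraaryl tetrahydrofuran (O1, C2–C5) is joined through C3 to C4' of a 2,3-diaryl-2,3-dihydrobenzofuran (O1', C2', C3'; ring A = C3a'–C7a'). Its six stereocentres fall into two clusters: in the tetrahydrofuran, C2 (S), C3 (S) and C4 (R) carry their aryl groups all cis while the aryl group on C5 (S) is trans to the one on C4, and in the dihydrobenzofuran C2' (R) and C3' (R) carry trans aryl groups. The clusters are separated by the C3–C4' bond, across which no relay of stereochemical information can be relied on, so each must be set in absolute terms and then matched. The sensitive groups are eight free phenols, three benzylic ether carbons whose aryl group carries a para oxygen (C2, C5, C2'; they ionise in acid and open through quinone methides in base), and the benzylic methine hydrogens at C3, C4 and the doubly benzylic C3', whose loss would scramble the configuration. The hard points are the contra-thermodynamic cis,cis triad C2–C3–C4 next to a trans C4–C5 pair, the crowding around ring A, and six similar electron-rich arenes that forbid late electrophilic aromatic chemistry. The strategy rests on C2': a cation there is stabilised by the para oxygen of its 4-hydroxyphenyl group, so the C2'–O1' and C3'–H bonds can both come from a flat, achiral triarylethylene whose ring A carries a free hydroxyl ortho to the alkene and a bromine at the future C4'.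

## Retrosynthetic reasoning

**23 to 22.** The eight O–H bonds are traced back to O–CH3. Methyl ethers are the only phenol protection that survives every reagent class in the route (Lewis acids, Grignard reagents, a strong Brønsted acid, hydrogenation, hydride). The forward step has to strip eight methyl groups without ionising the C–O bonds at C2, C5 and C2'.

**22 to 19 and 20.** The C5–aryl bond is cut. C5 is the one ring carbon that sits at the carbonyl oxidation level in a lactone precursor. Its aryl group is trans to its neighbour, which is what an external nucleophile gives when it attacks a ring oxocarbenium ion whose other three substituents all block the same face. The forward reaction (through arylzinc 21) must deliver a 4-methoxyphenyl group to that cation without loss of the C4 hydrogen. Sulfone 19 is an activated form of lactol 18, which is the half-reduced form of lactone 17.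

**17 to 16.** The C3–H and C4–H bonds are removed, giving butenolide 16. Both centres then follow from one syn addition of hydrogen, and the only stereocentre left on the five-membered ring, C2, directs it. Addition anti to the C2 aryl gives exactly the all-cis triad, which no equilibrating method would give.

**16 to 8 and 12.** Two bonds at the alkene are cut: C3–C4' (to the aryl bromide 8) and C4–C5 (to a one-carbon electrophile at the acid oxidation level). What remains is the propargylic alcohol 12. In the forward direction the Grignard reagent 13 from 8 adds across the alkyne of 12 under direction of its alkoxide, the vinylmagnesium 14 is carboxylated, and the hydroxy acid 15 closes to 16. This is the most convergent cut because it joins the two stereo-clusters and builds the whole butenolide in one operation. The configuration at C2 is brought in with 12.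

**12 to 9 and 10.** The carbinol C–C(alkyne) bond is cut, giving a terminal alkyne and an aromatic aldehyde. Catalytic asymmetric alkynylation, through zinc acetylide 11, sets C2.

**8 to 7.** This is the key disconnection: the C2'–O1' bond and the C3'–H bond are removed together, leaving phenol 7, a flat triarylethylene without any stereocentre. Both stereocentres of the dihydrobenzofuran then have to be created by a chiral acid in one ring closure. The gain is that everything before this step is achiral carbonyl chemistry and the bromine for the later coupling is already in place.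

**7 to 6, then to 4 and 5; 4 to 3; 3 to 1 and 2.** The alkene comes from dehydration of tertiary alcohol 6. The C–C bond between the carbinol carbon and the benzylic CH2 is cut to give ketone 4 and the benzylic Grignard reagent 5. The free hydroxyl of 4 comes from the methoxy group ortho to the carbonyl in 3, which is the only one that can chelate. The aryl–carbonyl bond of 3 is cut to the bromodimethoxybenzene 1 and the acid chloride 2. The position of attack on 1 (para to one methoxy, ortho to bromine) gives the required 1,2,3,5-pattern of ring A directly.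

## Alternatives that were turned down

**Alternative 1:** Ring A is built last. The C4'–C5' and C3a'–C7a' bonds are cut, so that the ynone A2, which carries the finished tetrahydrofuran on its alkyne carbon, and the diene 1,3-dimethoxy-1-(trimethylsilyloxy)buta-1,3-diene A3 would combine in a [4+2] cycloaddition. Elimination and aromatisation would give the 2-hydroxybenzophenone A1.
- For it: the polarisation of A2 and A3 fixes the substitution pattern of ring A (hydroxyl ortho to the ketone, methoxy para) without any question of Friedel–Crafts orientation or selective ether cleavage. On that point it is stronger than steps 1 and 2 here.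
- Against it: A2 needs the complete tetrahydrofuran with an alkynyl group on C3 before anything else exists, and a directed carbomagnesiation cannot supply that. Its alkyne is flanked by a fully substituted ring carbon, which makes it a poor partner for the diene A3 in a thermal cycloaddition.
- The decisive point: A1 is only a benzophenone. C2' and C3' would still have to be made by benzyl addition, dehydration and an asymmetric ring closure, now on a late intermediate with two acid-labile benzylic C–O bonds in the tetrahydrofuran. The hardest stereochemical problem is postponed, not solved. The chosen route runs the same ring closure at step 5 on a four-step achiral phenol.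

**Alternative 2:** The 3,5-dihydroxyphenyl ring on C3' is made from an open chain. The triketone A5, a 3,5-dioxohexanoyl group on C3' of the bromodihydrobenzofuran, would fold in aqueous alkali by aldol condensation of its terminal methyl onto the ketone next to C3'. Dehydration and enolisation would give the resorcinol A4.
- For it: the ring arrives as a free diol, so two fewer ethers need cleaving at the end. The precursor is a 3-acyl dihydrobenzofuran, a class for which enantioselective carbene C–H insertion is established, so its stereocentres could rest on precedent. On that point it is stronger than the unprecedented step 5.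
- Against it: in A5 the C3' hydrogen is alpha to a ketone and beta to the C2'–O1' aryl ether. Hydroxide should epimerise C3' and open the dihydrofuran ring by beta-elimination before or while the chain folds. The triketone A5 can also close in other ways (pyranone, other aldol modes).
- Step economy: several steps are spent making an arene that can be bought as the acid chloride 2, and the two free phenols of A4 would need re-protection before the organomagnesium steps. The chosen route brings this ring in with step 1.

**Alternative 3:** The tetrahydrofuran is made by a [4+1] annulation. The O1–C5 and C5–C4 bonds are cut, so that the α-aryl enone A7, which carries the dihydrobenzofuran, would react under copper catalysis with the diazo compound A8. Carbene transfer to the carbonyl oxygen, then 1,5-electrocyclisation of the ylide, would give the 4,5-dihydrofuran A6 with trans aryl groups at C4 and C5. Reduction of its C2=C3 bond would follow.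
- For it: all four aryl groups of the tetrahydrofuran are in place after one step. This is shorter than steps 7 to 11 here, and on step count for this half it is stronger.
- Against it: a donor carbene without an acceptor group, as A8 would give, is expected to cyclopropanate, dimerise or decompose as readily as it forms the ylide. The annulation must also be selective relative to the existing C2'/C3' centres of A7. The last reduction has to add hydrogen to the tetrasubstituted, tetra-aryl enol ether of A6 anti to the C4 aryl but syn to the C5 aryl, so the facial bias is weak, and the enol ether is labile to acid and hydrogenolysis.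
- Comparison: it has two uncertain steps late in the sequence, against one uncertain step early here. It also gives no answer for the dihydrobenzofuran itself, because A7 still needs that half in enantiopure form.

Key step: step 5

Assumption: the sense of induction of an imidodiphosphorimidate acid on this new substrate class cannot be derived from precedent; the catalyst, HN[P(=NSO2CF3)(O2C20H10Ar2)]2 from two 3,3'-Ar2-1,1'-bi-2-naphthol units of like configuration with Ar = 3,5-(CF3)2C6H3 as first choice, is defined as the enantiomer that gives (2R,3R)-8.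

Assumption: in step 6 (S)-1,1'-bi-2-naphthol is taken as the ligand that directs the alkynyl group to the Si face of the aldehyde; the (R)-ligand is used if the sense proves opposite.

## Route

Step 1
Reactants: 1 1-bromo-3,5-dimethoxybenzene; 2 3,5-dimethoxybenzoyl chloride
Product: 3 (2-bromo-4,6-dimethoxyphenyl)(3,5-dimethoxyphenyl)methanone
Conditions: AlCl3 (1.2 equiv), CH2Cl2, 0 °C
Reagents that add atoms: none
Why: Friedel–Crafts acylation; the acylium ion should attack C2 of 1, para to one methoxy group and ortho to the other, not the crowded position between the two methoxy groups, and the ketone formed is deactivated against a second acylation. Any material that loses the methyl group ortho to the carbonyl under AlCl3 is already compound 4 and is carried into step 2.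

Step 2
Reactants: 3 (2-bromo-4,6-dimethoxyphenyl)(3,5-dimethoxyphenyl)methanone
Product: 4 (2-bromo-6-hydroxy-4-methoxyphenyl)(3,5-dimethoxyphenyl)methanone
Conditions: BCl3 (1.5 equiv), CH2Cl2, –78 → 0 °C; H2O
Reagents that add atoms: none
Why: Chelation-controlled aryl methyl ether cleavage; boron binds the carbonyl oxygen and the ortho methoxy oxygen in a six-membered chelate, so only that methyl group should be lost, while the para methoxy group and the meta methoxy groups of the other ring have no such assistance.

Step 3
Reactants: 4 (2-bromo-6-hydroxy-4-methoxyphenyl)(3,5-dimethoxyphenyl)methanone; 5 (4-methoxybenzyl)magnesium chloride (commercial THF solution)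
Product: 6 3-bromo-2-[1-(3,5-dimethoxyphenyl)-1-hydroxy-2-(4-methoxyphenyl)ethyl]-5-methoxyphenol (racemic)
Conditions: 5 (3 equiv), THF, 0 °C → rt; aq. NH4Cl
Reagents that add atoms: none
Why: Grignard 1,2-addition; the first equivalent deprotonates the phenol, the magnesium phenoxide chelates the carbonyl, and the benzylic reagent, which has no β-hydrogen for reduction and meets a ketone without α-hydrogen for enolisation, should add to give the tertiary alcohol. Its stereocentre is removed in step 4, so the racemate is used.

Step 4
Reactants: 6 3-bromo-2-[1-(3,5-dimethoxyphenyl)-1-hydroxy-2-(4-methoxyphenyl)ethyl]-5-methoxyphenol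
Product: 7 3-bromo-2-[(Z)-1-(3,5-dimethoxyphenyl)-2-(4-methoxyphenyl)ethenyl]-5-methoxyphenol
Conditions: pyridinium p-toluenesulfonate (10 mol %), 4 Å molecular sieves, PhMe, 60 °C
Reagents that add atoms: none
Why: Acid-catalysed E1 dehydration; the tertiary, doubly benzylic alcohol ionises easily with help from the ortho hydroxyl and para methoxy groups of ring A (an ortho-quinone methide), and loss of a proton from the CH2 group gives the triarylethylene. The pyridinium acid is too weak to protonate the alkene, so no racemic ring closure is expected; the Z isomer is drawn and any E isomer is carried along because both converge in step 5.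

Step 5
Reactants: 7 3-bromo-2-[(Z)-1-(3,5-dimethoxyphenyl)-2-(4-methoxyphenyl)ethenyl]-5-methoxyphenol
Product: 8 (2R,3R)-4-bromo-3-(3,5-dimethoxyphenyl)-6-methoxy-2-(4-methoxyphenyl)-2,3-dihydro-1-benzofuran
Conditions: imidodiphosphorimidate acid HN[P(=NSO2CF3)(O2C20H10Ar2)]2, Ar = 3,5-(CF3)2C6H3 (5 mol %, using the enantiomer that gives the (2R,3R)-dihydrobenzofuran), PhMe (0.05 M), –20 °C; quench with Et3N at full conversion
Reagents that add atoms: none
Why: Proposed new method: the strong, confined imidodiphosphorimidate acid should transfer its proton to C3' of the electron-rich triarylethylene, giving a 4-methoxybenzyl cation at C2' held as a contact ion pair with the chiral anion, and the neighbouring phenol oxygen should capture this cation to form the C2'–O1' bond and return the proton to the catalyst; the closest known reaction types are imidodiphosphorimidate-catalysed asymmetric intramolecular hydroalkoxylation of alkenes and the achiral acid-catalysed cyclisation of 2-hydroxystilbenes to 2-aryl-2,3-dihydrobenzofurans. The closure of the dihydrofuran ring is formally a 5-endo-trig O-cyclisation, since both alkene carbons end up in the ring, and it is feasible here because it runs stepwise through a discrete cation and not as a concerted attack on the π bond. C3' is set by the face on which the proton arrives or, if protonation is reversible, by which of the two enantiomeric ion pairs closes faster; in both cases the chiral counteranion controls it, and the phenol O–H can hydrogen-bond to that anion as a second point of contact. C2' is set relative to C3' by the substrate: the oxygen adds to the planar cation so that the 4-methoxyphenyl group avoids the 3,5-dimethoxyphenyl group on C3', which gives the trans ring, also the more stable isomer. The step needs productive regiochemistry of protonation, trans closure and enantioselection; the first is secured because only the C2' cation, stabilised by a coplanar para-methoxy donor, can be trapped in a five-membered ring, whereas protonation at C2' gives a tertiary cation (a protonated ortho-quinone methide) with no ring-closing exit, which returns to 7 and in passing equilibrates the alkene geometry. The bromine at C4' twists ring A out of the alkene plane, which holds the hydroxyl over the π system and should shorten the lifetime of the cation. Low temperature and a quench at full conversion are needed so that the product is not re-ionised at C2' and then deprotonated at C3', the only path that would erode the enantiomeric purity.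

Step 6
Reactants: 9 1-ethynyl-3,5-dimethoxybenzene; 10 4-methoxybenzaldehyde
Product: 12 (1R)-3-(3,5-dimethoxyphenyl)-1-(4-methoxyphenyl)prop-2-yn-1-ol, via ethylzinc acetylide 11 (not isolated)
Conditions: 9 (2 equiv), Et2Zn (2 equiv), PhMe, reflux; (S)-1,1'-bi-2-naphthol (20 mol %), Ti(OiPr)4 (50 mol %), Et2O, rt; then 10, rt
Reagents that add atoms: none
Why: Catalytic asymmetric addition of an alkynylzinc reagent to an aromatic aldehyde under a binaphthol–titanium Lewis acid, a reaction class that suits arylacetylenes and aromatic aldehydes. With the (S)-ligand the alkynyl group is expected on the Si face of 10, which gives the (R)-carbinol that becomes C2 of the tetrahydrofuran.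

Step 7
Reactants: 8 (2R,3R)-4-bromo-3-(3,5-dimethoxyphenyl)-6-methoxy-2-(4-methoxyphenyl)-2,3-dihydro-1-benzofuran; 12 (1R)-3-(3,5-dimethoxyphenyl)-1-(4-methoxyphenyl)prop-2-yn-1-ol
Product: 16 (5R)-3-(3,5-dimethoxyphenyl)-4-[(2R,3R)-3-(3,5-dimethoxyphenyl)-6-methoxy-2-(4-methoxyphenyl)-2,3-dihydro-1-benzofuran-4-yl]-5-(4-methoxyphenyl)furan-2(5H)-one, via arylmagnesium bromide 13 (not isolated), via vinylmagnesium chelate 14 (not isolated), via hydroxy acid 15 (not isolated)
Conditions: 8, Mg, LiCl, THF, rt; 12 (1.5 equiv), iPrMgCl (1.5 equiv), THF, 0 °C; combine, PhMe, 70 °C; CO2, –20 °C → rt; 1 M HCl, 0 °C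
Reagents that add atoms: carbon dioxide, O=C=O
Why: LiCl-assisted magnesium insertion gives the aryl Grignard reagent, which should add to the magnesium alkoxide of the propargylic alcohol by alkoxide-directed anti carbomagnesiation: the aryl group goes to the alkyne carbon next to the carbinol and magnesium to the aryl-stabilised distal carbon, closing a five-membered oxamagnesacycle. Carboxylation of the vinyl–magnesium bond and acidification give the (Z)-γ-hydroxy acid, which lactonises at once to the butenolide. The carbinol centre is not touched, and a minor enantiomer of either partner would appear as a separable diastereomer.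

Step 8
Reactants: 16 (5R)-3-(3,5-dimethoxyphenyl)-4-[(2R,3R)-3-(3,5-dimethoxyphenyl)-6-methoxy-2-(4-methoxyphenyl)-2,3-dihydro-1-benzofuran-4-yl]-5-(4-methoxyphenyl)furan-2(5H)-one
Product: 17 (3R,4S,5S)-3-(3,5-dimethoxyphenyl)-4-[(2R,3R)-3-(3,5-dimethoxyphenyl)-6-methoxy-2-(4-methoxyphenyl)-2,3-dihydro-1-benzofuran-4-yl]-5-(4-methoxyphenyl)oxolan-2-one (all-cis lactone)
Conditions: H2 (4 bar), Pd/C (10 wt %), EtOAc, rt
Reagents that add atoms: none
Why: Heterogeneous catalytic hydrogenation of a butenolide; both hydrogens should be delivered syn, to the face opposite the 4-methoxyphenyl group on the lactone C5. This sets the lactone C3 and C4 (C4 and C3 of the tetrahydrofuran) with all three aryl groups cis, and the neutral medium leaves the epimerisable α-aryl centre as formed.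

Step 9
Reactants: 17 (3R,4S,5S)-3-(3,5-dimethoxyphenyl)-4-[(2R,3R)-3-(3,5-dimethoxyphenyl)-6-methoxy-2-(4-methoxyphenyl)-2,3-dihydro-1-benzofuran-4-yl]-5-(4-methoxyphenyl)oxolan-2-one
Product: 18 (3R,4S,5S)-3-(3,5-dimethoxyphenyl)-4-[(2R,3R)-3-(3,5-dimethoxyphenyl)-6-methoxy-2-(4-methoxyphenyl)-2,3-dihydro-1-benzofuran-4-yl]-5-(4-methoxyphenyl)oxolan-2-ol (both C2 epimers)
Conditions: iBu2AlH (1.2 equiv), CH2Cl2, –78 °C; aq. potassium sodium tartrate
Reagents that add atoms: none
Why: Partial reduction of a γ-lactone to the lactol; the aluminium hemiacetal is stable at –78 °C, so over-reduction and enolisation of the α-aryl centre should both be avoided.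

Step 10
Reactants: 18 (3R,4S,5S)-3-(3,5-dimethoxyphenyl)-4-[(2R,3R)-3-(3,5-dimethoxyphenyl)-6-methoxy-2-(4-methoxyphenyl)-2,3-dihydro-1-benzofuran-4-yl]-5-(4-methoxyphenyl)oxolan-2-ol
Product: 19 (3R,4S,5S)-2-(benzenesulfonyl)-3-(3,5-dimethoxyphenyl)-4-[(2R,3R)-3-(3,5-dimethoxyphenyl)-6-methoxy-2-(4-methoxyphenyl)-2,3-dihydro-1-benzofuran-4-yl]-5-(4-methoxyphenyl)oxolane (both C2 epimers)
Conditions: PhSO2H (2 equiv), CaCl2, CH2Cl2, rt
Reagents that add atoms: benzenesulfinic acid, OS(=O)c1ccccc1
Why: Formation of a 2-sulfonyl cyclic ether from a lactol through the ring oxocarbenium ion; the sulfinic acid is its own mild catalyst and is not strong enough to ionise the other benzylic ether bonds.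

Step 11
Reactants: 19 (3R,4S,5S)-2-(benzenesulfonyl)-3-(3,5-dimethoxyphenyl)-4-[(2R,3R)-3-(3,5-dimethoxyphenyl)-6-methoxy-2-(4-methoxyphenyl)-2,3-dihydro-1-benzofuran-4-yl]-5-(4-methoxyphenyl)oxolane; 20 (4-methoxyphenyl)magnesium bromide (commercial THF solution)
Product: 22 (2R,3R)-4-[(2S,3S,4R,5S)-4-(3,5-dimethoxyphenyl)-2,5-bis(4-methoxyphenyl)oxolan-3-yl]-3-(3,5-dimethoxyphenyl)-6-methoxy-2-(4-methoxyphenyl)-2,3-dihydro-1-benzofuran, via bis(4-methoxyphenyl)zinc 21 (not isolated)
Conditions: 20 (3 equiv), ZnBr2 (1.5 equiv), THF, 0 °C → rt; then 19, rt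
Reagents that add atoms: none
Why: Substitution of a 2-sulfonyl cyclic ether by an arylzinc reagent; the zinc and magnesium halides ionise the C–S bond to the oxocarbenium ion, and the aryl group should be transferred to C5 from the face opposite the three cis aryl groups, that is trans to the aryl on C4, which sets C5 (S). The reagent is a poor base, which limits loss of the C4 hydrogen.

Step 12
Reactants: 22 (2R,3R)-4-[(2S,3S,4R,5S)-4-(3,5-dimethoxyphenyl)-2,5-bis(4-methoxyphenyl)oxolan-3-yl]-3-(3,5-dimethoxyphenyl)-6-methoxy-2-(4-methoxyphenyl)-2,3-dihydro-1-benzofuran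
Product: 23 5-[(2R,3R)-4-[(2S,3S,4R,5S)-4-(3,5-dihydroxyphenyl)-2,5-bis(4-hydroxyphenyl)oxolan-3-yl]-6-hydroxy-2-(4-hydroxyphenyl)-2,3-dihydro-1-benzofuran-3-yl]benzene-1,3-diol
Conditions: BBr3 (20 equiv), CH2Cl2, –78 → 0 °C; MeOH, then aq. NaHCO3
Reagents that add atoms: none
Why: Lewis-acid cleavage of aryl methyl ethers (boron coordination, then bromide attack on the methyl group), the usual way to unveil permethylated oligostilbenes. No bond at a stereocentre is involved, and low temperature with a large excess of reagent is meant to finish the demethylation before the benzylic ring C–O bonds ionise.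

## Compound list

1 | 1-bromo-3,5-dimethoxybenzene | COc1cc(Br)cc(OC)c1 | starting material
2 | 3,5-dimethoxybenzoyl chloride | COc1cc(cc(OC)c1)C(Cl)=O | starting material
3 | (2-bromo-4,6-dimethoxyphenyl)(3,5-dimethoxyphenyl)methanone | COc1cc(OC)c(C(=O)c2cc(OC)cc(OC)c2)c(Br)c1 | intermediate
4 | (2-bromo-6-hydroxy-4-methoxyphenyl)(3,5-dimethoxyphenyl)methanone | COc1cc(O)c(C(=O)c2cc(OC)cc(OC)c2)c(Br)c1 | intermediate
5 | (4-methoxybenzyl)magnesium chloride | COc1ccc(C[Mg]Cl)cc1 | starting material
6 | 3-bromo-2-[1-(3,5-dimethoxyphenyl)-1-hydroxy-2-(4-methoxyphenyl)ethyl]-5-methoxyphenol (racemic) | COc1cc(O)c(C(O)(Cc2ccc(OC)cc2)c2cc(OC)cc(OC)c2)c(Br)c1 | intermediate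
7 | 3-bromo-2-[(Z)-1-(3,5-dimethoxyphenyl)-2-(4-methoxyphenyl)ethenyl]-5-methoxyphenol | Oc1cc(OC)cc(Br)c1/C(=C\c1ccc(OC)cc1)c1cc(OC)cc(OC)c1 | intermediate
8 | (2R,3R)-4-bromo-3-(3,5-dimethoxyphenyl)-6-methoxy-2-(4-methoxyphenyl)-2,3-dihydro-1-benzofuran | Brc1cc(OC)cc2c1[C@@H](c1cc(OC)cc(OC)c1)[C@H](c1ccc(OC)cc1)O2 | intermediate
9 | 1-ethynyl-3,5-dimethoxybenzene | C#Cc1cc(OC)cc(OC)c1 | starting material
10 | 4-methoxybenzaldehyde | COc1ccc(C=O)cc1 | starting material
11 | ethyl[(3,5-dimethoxyphenyl)ethynyl]zinc | CC[Zn]C#Cc1cc(OC)cc(OC)c1 | intermediate (not isolated)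
12 | (1R)-3-(3,5-dimethoxyphenyl)-1-(4-methoxyphenyl)prop-2-yn-1-ol | COc1ccc([C@H](C#Cc2cc(OC)cc(OC)c2)O)cc1 | intermediate
13 | [(2R,3R)-3-(3,5-dimethoxyphenyl)-6-methoxy-2-(4-methoxyphenyl)-2,3-dihydro-1-benzofuran-4-yl]magnesium bromide | Br[Mg]c1cc(OC)cc2c1[C@@H](c1cc(OC)cc(OC)c1)[C@H](c1ccc(OC)cc1)O2 | intermediate (not isolated)
14 | (5R)-3-(3,5-dimethoxyphenyl)-4-[(2R,3R)-3-(3,5-dimethoxyphenyl)-6-methoxy-2-(4-methoxyphenyl)-2,3-dihydro-1-benzofuran-4-yl]-5-(4-methoxyphenyl)-2,5-dihydro-1,2-oxamagnesole (cyclic vinylmagnesium alkoxide) | COc1ccc([C@H]2O[Mg]C(c3cc(OC)cc(OC)c3)=C2c2cc(OC)cc3c2[C@@H](c2cc(OC)cc(OC)c2)[C@H](c2ccc(OC)cc2)O3)cc1 | intermediate (not isolated)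
15 | (2Z,4R)-2-(3,5-dimethoxyphenyl)-3-[(2R,3R)-3-(3,5-dimethoxyphenyl)-6-methoxy-2-(4-methoxyphenyl)-2,3-dihydro-1-benzofuran-4-yl]-4-hydroxy-4-(4-methoxyphenyl)but-2-enoic acid | COc1ccc([C@@H](O)/C(c2cc(OC)cc3c2[C@@H](c2cc(OC)cc(OC)c2)[C@H](c2ccc(OC)cc2)O3)=C(\C(O)=O)c2cc(OC)cc(OC)c2)cc1 | intermediate (not isolated)
16 | (5R)-3-(3,5-dimethoxyphenyl)-4-[(2R,3R)-3-(3,5-dimethoxyphenyl)-6-methoxy-2-(4-methoxyphenyl)-2,3-dihydro-1-benzofuran-4-yl]-5-(4-methoxyphenyl)furan-2(5H)-one | COc1ccc([C@H]2OC(=O)C(c3cc(OC)cc(OC)c3)=C2c2cc(OC)cc3c2[C@@H](c2cc(OC)cc(OC)c2)[C@H](c2ccc(OC)cc2)O3)cc1 | intermediate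
17 | (3R,4S,5S)-3-(3,5-dimethoxyphenyl)-4-[(2R,3R)-3-(3,5-dimethoxyphenyl)-6-methoxy-2-(4-methoxyphenyl)-2,3-dihydro-1-benzofuran-4-yl]-5-(4-methoxyphenyl)oxolan-2-one | COc1ccc([C@H]2OC(=O)[C@@H](c3cc(OC)cc(OC)c3)[C@H]2c2cc(OC)cc3c2[C@@H](c2cc(OC)cc(OC)c2)[C@H](c2ccc(OC)cc2)O3)cc1 | intermediate
18 | (3R,4S,5S)-3-(3,5-dimethoxyphenyl)-4-[(2R,3R)-3-(3,5-dimethoxyphenyl)-6-methoxy-2-(4-methoxyphenyl)-2,3-dihydro-1-benzofuran-4-yl]-5-(4-methoxyphenyl)oxolan-2-ol (both C2 epimers) | COc1ccc([C@H]2OC(O)[C@@H](c3cc(OC)cc(OC)c3)[C@H]2c2cc(OC)cc3c2[C@@H](c2cc(OC)cc(OC)c2)[C@H](c2ccc(OC)cc2)O3)cc1 | intermediate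
19 | (3R,4S,5S)-2-(benzenesulfonyl)-3-(3,5-dimethoxyphenyl)-4-[(2R,3R)-3-(3,5-dimethoxyphenyl)-6-methoxy-2-(4-methoxyphenyl)-2,3-dihydro-1-benzofuran-4-yl]-5-(4-methoxyphenyl)oxolane (both C2 epimers) | COc1ccc([C@H]2OC(S(=O)(=O)c3ccccc3)[C@@H](c3cc(OC)cc(OC)c3)[C@H]2c2cc(OC)cc3c2[C@@H](c2cc(OC)cc(OC)c2)[C@H](c2ccc(OC)cc2)O3)cc1 | intermediate
20 | (4-methoxyphenyl)magnesium bromide | COc1ccc([Mg]Br)cc1 | starting material
21 | bis(4-methoxyphenyl)zinc | COc1ccc([Zn]c2ccc(OC)cc2)cc1 | intermediate (not isolated)
22 | (2R,3R)-4-[(2S,3S,4R,5S)-4-(3,5-dimethoxyphenyl)-2,5-bis(4-methoxyphenyl)oxolan-3-yl]-3-(3,5-dimethoxyphenyl)-6-methoxy-2-(4-methoxyphenyl)-2,3-dihydro-1-benzofuran | COc1ccc([C@H]2O[C@H](c3ccc(OC)cc3)[C@@H](c3cc(OC)cc(OC)c3)[C@H]2c2cc(OC)cc3c2[C@@H](c2cc(OC)cc(OC)c2)[C@H](c2ccc(OC)cc2)O3)cc1 | intermediate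
23 | 5-[(2R,3R)-4-[(2S,3S,4R,5S)-4-(3,5-dihydroxyphenyl)-2,5-bis(4-hydroxyphenyl)oxolan-3-yl]-6-hydroxy-2-(4-hydroxyphenyl)-2,3-dihydro-1-benzofuran-3-yl]benzene-1,3-diol | Oc1ccc([C@H]2O[C@H](c3ccc(O)cc3)[C@@H](c3cc(O)cc(O)c3)[C@H]2c2cc(O)cc3c2[C@@H](c2cc(O)cc(O)c2)[C@H](c2ccc(O)cc2)O3)cc1 | target

## Step count and least certain steps

Total: 12 steps. Longest linear sequence: 11 steps (steps 1 to 5 and 7 to 12, from 1 and 2). Step 6 is a one-step side branch.

**Step 5 (key step, new method).**
- What may go wrong: poor facial discrimination, because the benzylic cation may be too long-lived and too loosely paired for the anion to control both proton delivery and ring closure. Non-productive protonation at C2' may be followed by intermolecular Friedel–Crafts capture by another electron-rich arene (oligomerisation). Enantiomeric purity may erode through re-ionisation of the product at C2' and loss of the C3' proton.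
- Fallback (known chemistry): from 7, ring closure with an achiral sulfonic acid (TsOH·H2O, 10 mol %, PhMe, 40 °C), the established acid-catalysed cyclisation of 2-hydroxystilbenes, should give the trans-dihydrobenzofuran as a racemate, that is 8 together with its mirror image (2S,3S)-4-bromo-3-(3,5-dimethoxyphenyl)-6-methoxy-2-(4-methoxyphenyl)-2,3-dihydro-1-benzofuran F1. Preparative chromatography on a chiral stationary phase then removes F1, and the route is rejoined at 8. Because 12 is a single enantiomer, incompletely resolved material would be upgraded again at 16, where the wrong enantiomer appears as a separable diastereomer.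

**Step 7.**
- What may go wrong: slow or failed carbomagnesiation, because the Grignard reagent 13 carries a bulky diarylmethine group next to the carbon–magnesium bond and must add to an internal alkyne. Protonation of 13 during the long heating would then dominate.
- Fallback: from 8, Miyaura borylation (B2pin2, Pd(dppf)Cl2, KOAc, dioxane, 90 °C) gives the pinacol boronate F2. In parallel, methyl (2R)-2-hydroxy-2-(4-methoxyphenyl)acetate is acylated with (3,5-dimethoxyphenyl)acetyl chloride (pyridine, CH2Cl2) to the O-acyl mandelate F3. Dieckmann condensation (LiN(SiMe3)2, THF, –78 → 0 °C) gives the tetronic acid F4, and Tf2O with iPr2NEt gives the enol triflate F5. Suzuki–Miyaura coupling of F2 with F5 (Pd(OAc)2, SPhos, K3PO4, PhMe/H2O, 60 °C) rejoins the route at 16. Any loss of configuration at the lactone C5 under base would show as a diastereomer of 16 and be removed by chromatography.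

**Step 8.**
- What may go wrong: hydrogenolysis of the allylic and benzylic C5–O bond of the butenolide (ring opening to an acid) or of the C2'–O1' bond, or no reaction at all, because the tetrasubstituted alkene is shielded by three aryl groups.
- Fallback: from 16, conjugate hydride reduction with hexameric triphenylphosphine copper hydride [(Ph3P)CuH]6 in THF, then protonation of the copper enolate with a bulky phenol at low temperature. Hydride should add to the β-carbon anti to the 4-methoxyphenyl group and the proton should arrive at the α-carbon from the face opposite the new β-aryl group, giving the same all-cis lactone 17. No new isolated compound arises on this path, which is entered as F0.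

**Step 11.**
- What may go wrong: loss of the C4 configuration by elimination of sulfinate or of a proton from the oxocarbenium ion to a 2,3-dihydrofuran, or attack from the wrong face if the ion pair is tight on the open face.
- Fallback: from 18, acetylation (Ac2O, pyridine, 4-(dimethylamino)pyridine) gives the lactol acetate F6. Friedel–Crafts arylation of its oxocarbenium ion with anisole (BF3·OEt2, CH2Cl2, –40 °C), with a C–H nucleophile in place of an organometal, should give the para-substituted trans product and rejoin the route at 22.

**Step 12.**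
- What may go wrong: ionisation of the benzylic C–O bonds at C2, C5 or C2' by the Lewis acid, each being para to an oxygen-bearing aryl group, with ring opening by bromide or epimerisation; or incomplete cleavage of the eight ethers.
- Fallback: from 22, nucleophilic demethylation without a Lewis acid (NaSEt, DMF, 120 °C, SN2 attack of thiolate on the methyl groups) leads directly to 23, with no new compound on the way, which is entered as F0. Reaction time should be kept short, because phenoxide-assisted opening of the benzylic ethers is then the concern.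

## Further compounds

F1 | step 5 | (2S,3S)-4-bromo-3-(3,5-dimethoxyphenyl)-6-methoxy-2-(4-methoxyphenyl)-2,3-dihydro-1-benzofuran (mirror image of 8, formed together with 8 as the racemate) | Brc1cc(OC)cc2c1[C@H](c1cc(OC)cc(OC)c1)[C@@H](c1ccc(OC)cc1)O2
F2 | step 7 | 2-[(2R,3R)-3-(3,5-dimethoxyphenyl)-6-methoxy-2-(4-methoxyphenyl)-2,3-dihydro-1-benzofuran-4-yl]-4,4,5,5-tetramethyl-1,3,2-dioxaborolane | CC1(C)OB(OC1(C)C)c1cc(OC)cc2c1[C@@H](c1cc(OC)cc(OC)c1)[C@H](c1ccc(OC)cc1)O2
F3 | step 7 | methyl (2R)-2-{[(3,5-dimethoxyphenyl)acetyl]oxy}-2-(4-methoxyphenyl)acetate | COc1ccc([C@H](C(=O)OC)OC(=O)Cc2cc(OC)cc(OC)c2)cc1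
F4 | step 7 | (5R)-3-(3,5-dimethoxyphenyl)-4-hydroxy-5-(4-methoxyphenyl)furan-2(5H)-one | COc1ccc([C@H]2OC(=O)C(c3cc(OC)cc(OC)c3)=C2O)cc1
F5 | step 7 | (2R)-4-(3,5-dimethoxyphenyl)-2-(4-methoxyphenyl)-5-oxo-2,5-dihydrofuran-3-yl trifluoromethanesulfonate | COc1ccc([C@H]2OC(=O)C(c3cc(OC)cc(OC)c3)=C2OS(=O)(=O)C(F)(F)F)cc1
F0 | step 8 | none | none
F6 | step 11 | (3R,4S,5S)-3-(3,5-dimethoxyphenyl)-4-[(2R,3R)-3-(3,5-dimethoxyphenyl)-6-methoxy-2-(4-methoxyphenyl)-2,3-dihydro-1-benzofuran-4-yl]-5-(4-methoxyphenyl)oxolan-2-yl acetate (both C2 epimers) | COc1ccc([C@H]2OC(OC(C)=O)[C@@H](c3cc(OC)cc(OC)c3)[C@H]2c2cc(OC)cc3c2[C@@H](c2cc(OC)cc(OC)c2)[C@H](c2ccc(OC)cc2)O3)cc1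
F0 | step 12 | none | none
A1 | alternative 1 | (3,5-dimethoxyphenyl){2-[(2S,3S,4R,5S)-4-(3,5-dimethoxyphenyl)-2,5-bis(4-methoxyphenyl)oxolan-3-yl]-6-hydroxy-4-methoxyphenyl}methanone | COc1ccc([C@H]2O[C@H](c3ccc(OC)cc3)[C@@H](c3cc(OC)cc(OC)c3)[C@H]2c2cc(OC)cc(O)c2C(=O)c2cc(OC)cc(OC)c2)cc1
A2 | alternative 1 | 1-(3,5-dimethoxyphenyl)-3-[(2S,3S,4R,5S)-4-(3,5-dimethoxyphenyl)-2,5-bis(4-methoxyphenyl)oxolan-3-yl]prop-2-yn-1-one | COc1ccc([C@H]2O[C@H](c3ccc(OC)cc3)[C@@H](c3cc(OC)cc(OC)c3)[C@H]2C#CC(=O)c2cc(OC)cc(OC)c2)cc1
A3 | alternative 1 | 1,3-dimethoxy-1-(trimethylsilyloxy)buta-1,3-diene | COC(=C)C=C(OC)O[Si](C)(C)C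
A4 | alternative 2 | 5-[(2R,3R)-4-bromo-6-methoxy-2-(4-methoxyphenyl)-2,3-dihydro-1-benzofuran-3-yl]benzene-1,3-diol | Brc1cc(OC)cc2c1[C@@H](c1cc(O)cc(O)c1)[C@H](c1ccc(OC)cc1)O2
A5 | alternative 2 | 1-[(2R,3R)-4-bromo-6-methoxy-2-(4-methoxyphenyl)-2,3-dihydro-1-benzofuran-3-yl]hexane-1,3,5-trione | Brc1cc(OC)cc2c1[C@@H](C(=O)CC(=O)CC(C)=O)[C@H](c1ccc(OC)cc1)O2
A6 | alternative 3 | (2R,3R)-4-[(4S,5S)-4-(3,5-dimethoxyphenyl)-2,5-bis(4-methoxyphenyl)-4,5-dihydrofuran-3-yl]-3-(3,5-dimethoxyphenyl)-6-methoxy-2-(4-methoxyphenyl)-2,3-dihydro-1-benzofuran (trans at C4/C5 of the dihydrofuran) | COc1ccc(C2O[C@H](c3ccc(OC)cc3)[C@@H](c3cc(OC)cc(OC)c3)C=2c2cc(OC)cc3c2[C@@H](c2cc(OC)cc(OC)c2)[C@H](c2ccc(OC)cc2)O3)cc1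
A7 | alternative 3 | 3-(3,5-dimethoxyphenyl)-2-[(2R,3R)-3-(3,5-dimethoxyphenyl)-6-methoxy-2-(4-methoxyphenyl)-2,3-dihydro-1-benzofuran-4-yl]-1-(4-methoxyphenyl)prop-2-en-1-one (alkene geometry left open) | COc1ccc(C(=O)C(=Cc2cc(OC)cc(OC)c2)c2cc(OC)cc3c2[C@@H](c2cc(OC)cc(OC)c2)[C@H](c2ccc(OC)cc2)O3)cc1
A8 | alternative 3 | 1-(diazomethyl)-4-methoxybenzene | COc1ccc(C=[N+]=[N-])cc1
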